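**Two rates.** Set side by side the two rates that share the starting material: the enzyme step makes product, and the impurity step makes quenched substrate. Follow their ratio, the selectivity factor.

in all of them: enzyme 0.24 µM

|  | starting material | protic impurity | remark | time |
|---|---|---|---|---|
| zeta | 30 mM | 10 mM | run made earlier |  |
| flask | 20 mM | 10.0 mM |  | 5.0 h |

zeta run (percent of the starting material charged)

| time / min | starting material / % | product / % |
|---|---|---|
| 3.00 | 33.6 | 45.4 |
| 10.0 | 10.6 | 60.7 |
| 15.0 | 6.1 | 65.6 |
| 25.0 | 2.2 | 66.3 |
| 40.0 | 0.4 | 68.7 |
| 50.0 | 1.0 | 68.6 |
| 60.0 | 0 | 69.5 |

(standard deviation of a reading: 0.5 percentage points)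

* at 5.0 h, what has stopped the reaction, if anything has (it is still moving / all of the starting material has reacted)
* part of the starting material gone at 5.0 h
* the product standing at 5.0 h, as a percentage of the starting material charged
* amount of product if the flask were left three thousand times as long, in percent of the starting material charged

- reactions considered so far: starting material + enzyme -> product + enzyme; starting material + protic impurity -> quenched substrate; enzyme -> spent catalyst
- the reaction counts as stopped when no species that holds the starting material changes by six tenths of a point or more over the second half of the time

**The reach.** Let c(starting material) cancel from that ratio. The impurity step goes with c(impurity). Assume that the enzyme step slows roughly as one over c(product), and test this on zeta. Summing the ratio, with the enzyme taken as steady, then gives a constant. The last zeta reading, with 0.850 mM of impurity left, gives 13.3 mM for the reach B: c(product) over the square root of ln(impurity charged over impurity left). The zeta reading at 3.00 min gives 13.7 mM, close to it.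

**Going round.** Take the flask's starting material as gone by the end, as zeta reads 0% at 60.0 min. Each quenched substrate takes one impurity, so at the end of the flask c(product) is 20 mM minus 10.0 mM plus the impurity left. Start at c(product) = B and go round: 13.7 mM, then 13.5 mM, then 13.6 mM, or 68.0%.

**The forecast.** It says all of the starting material has reacted, with 100% gone. It gives 65% of product (59% to 70%), lower than my figure, and 65% in the long run: “Nothing shows product being lost”.

**The result.** In the flask all of the starting material has reacted: 100% is gone, with 67.9% of product at 5.0 h and 67.9% in the long run, inside the forecast's range.

    starting material + enzyme → product + enzyme, rate k1*[starting material]*[enzyme]/(1 + ([starting material]/Km1) + ([product]/Kp1)) (0.0965 M, 1.36 mM, k = 1.26 × 10⁵ M⁻¹ s⁻¹)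
    starting material + protic impurity → quenched substrate (k = 0.335 M⁻¹ s⁻¹)
    enzyme → spent catalyst (k = 5.04 × 10⁻⁴ s⁻¹)

**The neighbour.** The flask's own end gives a reach of 13.4 mM. Now take the neighbour with 25 mM of impurity, and solve the rule for c(product). From B the rounds swing to 7.43 mM and 11.1 mM. One more round from their midpoint gives 9.95 mM, or 49.7%. The neighbour flask stands at 48.6% of product.

The data are simulated with made-up constants, and the scatter is random.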